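**Retrosynthetic overview**

1. Target 29 ⇐ 28 ⇐ 26 ⇐ 25 by C9 desilylation, C6 tigloylation and C6 desilylation (germacrane numbers are used as labels, see the remark).
2. Key disconnection: the C7–C8 bond and the lactone C12–O bond of 25 are cut together. The enabling feature is the trans-fused α-methylene-γ-butyrolactone (ring O–C12–C11(=C13H2)–C7–C8) on the C7–C8 edge of the ten-membered carbocycle: the C8 carbinol carbon is homoallylic to the exocyclic C11=C13 alkene and C11 carries the acyl carbon. This is the retron of a carbonyl 2-(alkoxycarbonyl)allylation, so the open-chain bromo ester aldehyde 22 should give both rings in one Cr(II) operation.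
3. 22 ⇐ ynoate 17 (α-hydroxymethylation, bromination, PMB ether → CHO) ⇐ epoxy aldehyde 13 + methyl propiolate (Felkin addition) ⇐ Sharpless epoxidation of E-allylic alcohol 11 ⇐ Zr-catalysed carboalumination of alkyne 9.
4. 9 ⇐ anti-3-methyl-1,2-diol 6 ⇐ Sharpless epoxidation / Me3Al opening of (E)-oct-2-en-7-yn-1-ol 4 ⇐ hepta-1,6-diyne 1.
5. Ring order: oxirane first (step 8), then the ten-membered carbocycle and the γ-lactone together (step 16).

Key step: step 16

Remark: germacrane numbering is used only as labels (C8 = lactone O–CH, C7 = ring-fusion CH bearing C11, C6 = CH–O-tigloyl, C4/C5 = oxirane carbons, C9 = CH–OH, C10 = CH–CH3, C12 = lactone C=O, C13 = exocyclic CH2); the alkene geometry of 19–22 is drawn as the syn-hydroalumination product and is assumed not to matter, because the allylchromium species equilibrates.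

**Route**

Step 1
Reactants: 1 hepta-1,6-diyne
Product: 3 octa-2,7-diyn-1-ol, via lithium acetylide 2 (not isolated)
Conditions: n-BuLi (1.0 equiv, 1 in 2.5-fold excess and recovered), THF, −78 °C; (CH2O)n, −78 °C → rt
Reagents that add atoms: formaldehyde (from paraformaldehyde) C=O
Why: Mono-deprotonation of the terminal diyne and addition of the acetylide to formaldehyde (acetylide hydroxymethylation) should give the propargylic alcohol, the excess of diyne suppressing the bis-adduct.

Step 2
Reactants: 3 octa-2,7-diyn-1-ol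
Product: 4 (E)-oct-2-en-7-yn-1-ol
Conditions: LiAlH4, THF, 0 → 45 °C; aq. Rochelle salt
Reagents that add atoms: none
Why: Hydroxyl-directed trans-hydroalumination (LiAlH4 reduction of a propargylic alcohol) should reduce only the 2-alkyne to the E-alkene and leave the isolated terminal alkyne untouched.

Step 3
Reactants: 4 (E)-oct-2-en-7-yn-1-ol
Product: 5 [(2S,3S)-3-(pent-4-yn-1-yl)oxiran-2-yl]methanol
Conditions: Ti(OiPr)4 (10 mol %), L-(+)-DET (12 mol %), t-BuOOH, 4 Å MS, CH2Cl2, −20 °C
Reagents that add atoms: tert-butyl hydroperoxide CC(C)(C)OO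
Why: Sharpless asymmetric epoxidation of an E-disubstituted allylic alcohol with L-(+)-tartrate should deliver the (2S,3S)-epoxide under reagent control, which fixes the C9 oxygen and the face opened in step 4.

Step 4
Reactants: 5 [(2S,3S)-3-(pent-4-yn-1-yl)oxiran-2-yl]methanol
Product: 6 (2R,3R)-3-methyloct-7-yne-1,2-diol
Conditions: Me3Al (3 equiv), hexane/CH2Cl2, 0 °C → rt
Reagents that add atoms: trimethylaluminium C[Al](C)C
Why: Trimethylaluminium opening of a 2,3-epoxy alcohol occurs at C3 with inversion (the aluminium alkoxide activates the oxirane and methyl is delivered to the distal carbon), which should give the anti 3-methyl-1,2-diol and so set C10 relative to C9.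

Step 5
Reactants: 6 (2R,3R)-3-methyloct-7-yne-1,2-diol
Product: 8 (2R,3R)-1-[(4-methoxybenzyl)oxy]-3-methyloct-7-yn-2-ol, via stannylene acetal 7 (not isolated)
Conditions: Bu2SnO, toluene, reflux (−H2O); PMBCl, Bu4NI (cat.), toluene, 90 °C
Reagents that add atoms: 4-methoxybenzyl chloride COc1ccc(CCl)cc1
Why: Stannylene-acetal-mediated O-alkylation of a terminal 1,2-diol should occur selectively at the primary oxygen.

Step 6
Reactants: 8 (2R,3R)-1-[(4-methoxybenzyl)oxy]-3-methyloct-7-yn-2-ol
Product: 9 TBS ether of 8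
Conditions: TBSOTf, 2,6-lutidine, CH2Cl2, −78 → 0 °C
Reagents that add atoms: tert-butyldimethylsilyl triflate CC(C)(C)[Si](C)(C)OS(=O)(=O)C(F)(F)F
Why: Silyl triflate silylation of the hindered secondary alcohol installs a non-chelating C9 group that is needed later for Felkin control and survives to the last step.

Step 7
Reactants: 9 TBS ether of 8
Product: 11 (2E,7R,8R)-8-[(tert-butyldimethylsilyl)oxy]-9-[(4-methoxybenzyl)oxy]-3,7-dimethylnon-2-en-1-ol, via alkenylalane 10 (not isolated)
Conditions: Me3Al, Cp2ZrCl2 (25 mol %), CH2Cl2, 0 °C → rt; n-BuLi, THF, −78 °C; (CH2O)n, rt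
Reagents that add atoms: trimethylaluminium C[Al](C)C; formaldehyde (from paraformaldehyde) C=O
Why: Negishi zirconium-catalysed carboalumination adds Me–Al syn across the terminal alkyne with aluminium at the terminus, and hydroxymethylation of the derived alanate with retention should give the E-trisubstituted (geraniol-type) allylic alcohol.

Step 8
Reactants: 11 E-allylic alcohol
Product: 12 (2R,3R)-epoxy alcohol
Conditions: Ti(OiPr)4 (10 mol %), D-(−)-DET (12 mol %), t-BuOOH, 4 Å MS, CH2Cl2, −20 °C
Reagents that add atoms: tert-butyl hydroperoxide CC(C)(C)OO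
Why: Sharpless asymmetric epoxidation with D-(−)-tartrate should set C4 and C5 as the (2R,3R)-epoxide under reagent control that overrides the remote C9/C10 centres.

Step 9
Reactants: 12 (2R,3R)-epoxy alcohol
Product: 13 (2S,3R)-epoxy aldehyde
Conditions: Dess–Martin periodinane, NaHCO3, CH2Cl2, 0 °C → rt
Reagents that add atoms: none
Why: Buffered Dess–Martin oxidation should give the α,β-epoxy aldehyde without touching the oxirane, the PMB ether or the silyl ether.

Step 10
Reactants: 13 (2S,3R)-epoxy aldehyde; 14 methyl propiolate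
Product: 16 methyl (4R)-4-hydroxy-4-(epoxyalkyl)but-2-ynoate, via lithium methyl propiolate 15 (not isolated)
Conditions: 14, LiHMDS, THF, −78 °C; then 13, −78 °C; AcOH quench at −78 °C
Reagents that add atoms: none
Why: 1,2-Addition of the lithium acetylide under polar Felkin–Anh (Cornforth) control, with the oxirane C–O bond anti to the nucleophile and reinforced by the methyl group cis to the formyl group on the oxirane, should give the anti (erythro) epoxy alcohol and so set C6.

Step 11
Reactants: 16 hydroxy ynoate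
Product: 17 TES ether of 16
Conditions: TESOTf, 2,6-lutidine, CH2Cl2, −78 °C
Reagents that add atoms: triethylsilyl triflate CC[Si](CC)(CC)OS(=O)(=O)C(F)(F)F
Why: Low-temperature silylation avoids Payne rearrangement and gives a C6 silyl ether that is a poor leaving group in step 16 and can be removed before the C9 TBS ether.

Step 12
Reactants: 17 TES ether of 16
Product: 19 methyl (2Z,4R)-2-(hydroxymethyl)-4-[(triethylsilyl)oxy]-4-(epoxyalkyl)but-2-enoate, via vinylalane 18 (not isolated)
Conditions: DIBAL-H, NMO, THF, 0 °C; HCHO (gas), 0 °C → rt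
Reagents that add atoms: formaldehyde C=O
Why: Vinylalumination (syn 1,4-hydroalumination of the ynoate with the DIBAL-H–NMO complex, aluminium at the α-carbon) followed by trapping with formaldehyde should give the α-hydroxymethyl enoate, a β-substituted Morita–Baylis–Hillman-type adduct.

Step 13
Reactants: 19 hydroxymethyl enoate
Product: 20 methyl (2E,4R)-2-(bromomethyl)-4-[(triethylsilyl)oxy]-4-(epoxyalkyl)but-2-enoate
Conditions: CBr4, PPh3, CH2Cl2, 0 °C
Reagents that add atoms: carbon tetrabromide BrC(Br)(Br)Br
Why: Appel bromination converts the primary allylic alcohol into the 2-(bromomethyl)enoate under neutral conditions that the silyl ethers, the PMB ether and the oxirane should tolerate.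

Step 14
Reactants: 20 allylic bromide
Product: 21 primary alcohol (PMB removed)
Conditions: DDQ, CH2Cl2/pH 7 buffer, 0 °C
Reagents that add atoms: none
Why: Oxidative cleavage of the PMB ether with DDQ uses no nucleophile or base and should therefore spare the allylic bromide, the silyl ethers and the oxirane.

Step 15
Reactants: 21 primary alcohol
Product: 22 α-silyloxy aldehyde (open-chain cyclisation precursor)
Conditions: Dess–Martin periodinane, NaHCO3, CH2Cl2, 0 °C; used crude
Reagents that add atoms: none
Why: Buffered Dess–Martin oxidation should give the epimerisable α-silyloxy aldehyde without base and without nucleophiles that would alkylate on the bromide.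

Step 16
Reactants: 22 α-silyloxy aldehyde
Product: 25 9-O-TBS-6-O-TES α-methylene lactone (all stereocentres as in the target), via allylchromium 23 (not isolated), via chromium alkoxide 24 (not isolated)
Conditions: CrCl2 (8 equiv), THF/DMF, syringe-pump addition to 2–3 mM, rt; then 45 °C
Reagents that add atoms: none
Why: Two one-electron transfers from Cr(II) convert the allylic bromide into the γ-substituted 2-(methoxycarbonyl)allylchromium(III) species 23, which equilibrates by 1,3-metallotropy and adds through its γ-carbon (C7) to the tethered aldehyde carbon (C8) in a closed six-membered Zimmerman–Traxler transition state, after which the chromium alkoxide 24 acylates itself on the neighbouring methyl ester and expels methoxide; the closest known reaction type is the intramolecular Nozaki–Hiyama–Kishi 2-(alkoxycarbonyl)allylation/lactonisation used to close ten-membered germacranolide rings. The carbocycle closes by a 10-exo-trig addition to the C8=O group (SE2′ at the allyl unit) and the lactone by a 5-exo-trig acyl substitution at C12. C8 should be set by polar Felkin–Anh control from the non-chelating C9 silyloxy group (nucleophile anti to the C9–O bond, 8,9-anti), and C7 relative to C8 by the chair transition state in which both ring-forming arms (C9 on C8 and C6 on C7, the latter trans to the CH2Cr terminus as built into 22) are pseudo-equatorial, which gives the 7,8-anti adduct and hence the trans-fused lactone. The C6 centre is expected to reinforce this face: with C6–H eclipsing the allyl unit to avoid A(1,3) strain with the C11 substituent, the tether carbon C5 must lie on the side of the approaching aldehyde to span the ring, so the C6 silyloxy group points away from the forming bond and the 6,7-relationship of the target results. The step needs γ- over α-attack (inherent to allylchromium), cyclisation over oligomerisation (slow addition at high dilution), and survival of the allylic C6–O bond and the oxirane (a silyl ether is a poor leaving group for vinylogous β-elimination, and Cr(II)/Cr(III) leave epoxides untouched at room temperature).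

Step 17
Reactants: 25 bis-silyl lactone
Product: 26 C6 alcohol (C9-OTBS retained)
Conditions: HF·pyridine, pyridine, THF, 0 °C
Reagents that add atoms: none
Why: Buffered fluoride cleaves the secondary TES ether much faster than the more hindered TBS ether and should leave the oxirane and the α-methylene lactone intact.

Step 18
Reactants: 26 C6 alcohol; 27 tigloyl chloride
Product: 28 C6 tiglate (C9-OTBS)
Conditions: 27, Et3N, DMAP (cat.), CH2Cl2, 0 °C → rt
Reagents that add atoms: none
Why: DMAP-catalysed acylation of the secondary alcohol with the acid chloride should give the ester, and the E (tiglate) geometry is the thermodynamic one so isomerisation is not a concern.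

Step 19
Reactants: 28 C6 tiglate (C9-OTBS)
Product: 29 target
Conditions: HF·pyridine, pyridine, THF, 0 °C → rt
Reagents that add atoms: none
Why: Buffered HF·pyridine desilylation of the C9 TBS ether should spare the tiglate, the α-methylene lactone and the oxirane, which has no transannular alkene to trigger acid-induced cyclisation.

**Compound list**

1 | hepta-1,6-diyne | C#CCCCC#C | starting material
2 | lithium hepta-1,6-diyn-1-ide | [Li]C#CCCCC#C | intermediate
3 | octa-2,7-diyn-1-ol | OCC#CCCCC#C | intermediate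
4 | (E)-oct-2-en-7-yn-1-ol | OC/C=C/CCCC#C | intermediate
5 | [(2S,3S)-3-(pent-4-yn-1-yl)oxiran-2-yl]methanol | OC[C@@H]1O[C@H]1CCCC#C | intermediate
6 | (2R,3R)-3-methyloct-7-yne-1,2-diol | OC[C@H](O)[C@H](C)CCCC#C | intermediate
7 | 2,2-dibutyl-1,3,2-dioxastannolane (stannylene acetal) of diol 6 | CCCC[Sn]1(CCCC)OC[C@@H]([C@H](C)CCCC#C)O1 | intermediate
8 | (2R,3R)-1-[(4-methoxybenzyl)oxy]-3-methyloct-7-yn-2-ol | COc1ccc(COC[C@H](O)[C@H](C)CCCC#C)cc1 | intermediate
9 | tert-butyl{[(2R,3R)-1-[(4-methoxybenzyl)oxy]-3-methyloct-7-yn-2-yl]oxy}dimethylsilane | COc1ccc(COC[C@H](O[Si](C)(C)C(C)(C)C)[C@H](C)CCCC#C)cc1 | intermediate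
10 | (E)-alkenyldimethylalane from syn-methylalumination of 9 | COc1ccc(COC[C@H](O[Si](C)(C)C(C)(C)C)[C@H](C)CCC/C(C)=C/[Al](C)C)cc1 | intermediate
11 | (2E,7R,8R)-8-[(tert-butyldimethylsilyl)oxy]-9-[(4-methoxybenzyl)oxy]-3,7-dimethylnon-2-en-1-ol | COc1ccc(COC[C@H](O[Si](C)(C)C(C)(C)C)[C@H](C)CCC/C(C)=C/CO)cc1 | intermediate
12 | {(2R,3R)-3-[(4R,5R)-5-[(tert-butyldimethylsilyl)oxy]-6-[(4-methoxybenzyl)oxy]-4-methylhexyl]-3-methyloxiran-2-yl}methanol | COc1ccc(COC[C@H](O[Si](C)(C)C(C)(C)C)[C@H](C)CCC[C@@]2(C)O[C@@H]2CO)cc1 | intermediate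
13 | (2S,3R)-3-[(4R,5R)-5-[(tert-butyldimethylsilyl)oxy]-6-[(4-methoxybenzyl)oxy]-4-methylhexyl]-3-methyloxirane-2-carbaldehyde | COc1ccc(COC[C@H](O[Si](C)(C)C(C)(C)C)[C@H](C)CCC[C@@]2(C)O[C@@H]2C=O)cc1 | intermediate
14 | methyl propiolate | C#CC(=O)OC | starting material
15 | lithium 3-methoxy-3-oxoprop-1-yn-1-ide | [Li]C#CC(=O)OC | intermediate
16 | methyl (4R)-4-hydroxy-4-{(2R,3R)-3-[(4R,5R)-5-(TBSO)-6-(PMBO)-4-methylhexyl]-3-methyloxiran-2-yl}but-2-ynoate | COc1ccc(COC[C@H](O[Si](C)(C)C(C)(C)C)[C@H](C)CCC[C@@]2(C)O[C@@H]2[C@H](O)C#CC(=O)OC)cc1 | intermediate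
17 | methyl (4R)-4-[(triethylsilyl)oxy]-4-{(2R,3R)-3-[(4R,5R)-5-(TBSO)-6-(PMBO)-4-methylhexyl]-3-methyloxiran-2-yl}but-2-ynoate | COc1ccc(COC[C@H](O[Si](C)(C)C(C)(C)C)[C@H](C)CCC[C@@]2(C)O[C@@H]2[C@H](O[Si](CC)(CC)CC)C#CC(=O)OC)cc1 | intermediate
18 | α-(diisobutylalumino) enoate from syn-hydroalumination of 17 | COc1ccc(COC[C@H](O[Si](C)(C)C(C)(C)C)[C@H](C)CCC[C@@]2(C)O[C@@H]2[C@H](O[Si](CC)(CC)CC)/C=C(/[Al](CC(C)C)CC(C)C)C(=O)OC)cc1 | intermediate
19 | methyl (2Z,4R)-2-(hydroxymethyl)-4-[(triethylsilyl)oxy]-4-{(2R,3R)-3-[(4R,5R)-5-(TBSO)-6-(PMBO)-4-methylhexyl]-3-methyloxiran-2-yl}but-2-enoate | COc1ccc(COC[C@H](O[Si](C)(C)C(C)(C)C)[C@H](C)CCC[C@@]2(C)O[C@@H]2[C@H](O[Si](CC)(CC)CC)/C=C(/CO)C(=O)OC)cc1 | intermediate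
20 | methyl (2E,4R)-2-(bromomethyl)-4-[(triethylsilyl)oxy]-4-{(2R,3R)-3-[(4R,5R)-5-(TBSO)-6-(PMBO)-4-methylhexyl]-3-methyloxiran-2-yl}but-2-enoate | COc1ccc(COC[C@H](O[Si](C)(C)C(C)(C)C)[C@H](C)CCC[C@@]2(C)O[C@@H]2[C@H](O[Si](CC)(CC)CC)/C=C(/CBr)C(=O)OC)cc1 | intermediate
21 | methyl (2E,4R)-2-(bromomethyl)-4-[(triethylsilyl)oxy]-4-{(2R,3R)-3-[(4R,5R)-5-(TBSO)-6-hydroxy-4-methylhexyl]-3-methyloxiran-2-yl}but-2-enoate | OC[C@H](O[Si](C)(C)C(C)(C)C)[C@H](C)CCC[C@@]1(C)O[C@@H]1[C@H](O[Si](CC)(CC)CC)/C=C(/CBr)C(=O)OC | intermediate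
22 | methyl (2E,4R)-2-(bromomethyl)-4-[(triethylsilyl)oxy]-4-{(2R,3R)-3-[(4R,5R)-5-(TBSO)-4-methyl-6-oxohexyl]-3-methyloxiran-2-yl}but-2-enoate | O=C[C@H](O[Si](C)(C)C(C)(C)C)[C@H](C)CCC[C@@]1(C)O[C@@H]1[C@H](O[Si](CC)(CC)CC)/C=C(/CBr)C(=O)OC | intermediate
23 | allylchromium(III) dichloride derived from 22 (CH2Br replaced by CH2CrCl2) | O=C[C@H](O[Si](C)(C)C(C)(C)C)[C@H](C)CCC[C@@]1(C)O[C@@H]1[C@H](O[Si](CC)(CC)CC)/C=C(/C[Cr](Cl)Cl)C(=O)OC | intermediate
24 | chromium(III) alkoxide of the ten-membered C8-hydroxy 2-(cycloalkyl)acrylate methyl ester (C7–C8 bond formed, lactone open) | Cl[Cr](Cl)O[C@@H]1[C@H](O[Si](C)(C)C(C)(C)C)[C@H](C)CCC[C@@]2(C)O[C@@H]2[C@H](O[Si](CC)(CC)CC)[C@H]1C(=C)C(=O)OC | intermediate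
25 | 9-O-TBS-6-O-TES-4,5-epoxygermacr-11(13)-en-12,8-olide, trans-fused, stereocentres as in the target | C=C1C(=O)O[C@@H]2[C@H](O[Si](C)(C)C(C)(C)C)[C@H](C)CCC[C@@]3(C)O[C@@H]3[C@H](O[Si](CC)(CC)CC)[C@@H]12 | intermediate
26 | 9-O-TBS-6-hydroxy-4,5-epoxygermacr-11(13)-en-12,8-olide, stereocentres as in the target | C=C1C(=O)O[C@@H]2[C@H](O[Si](C)(C)C(C)(C)C)[C@H](C)CCC[C@@]3(C)O[C@@H]3[C@H](O)[C@@H]12 | intermediate
27 | tigloyl chloride, (E)-2-methylbut-2-enoyl chloride | C/C=C(\C)C(=O)Cl | starting material
28 | 9-O-TBS-6-O-tigloyl-4,5-epoxygermacr-11(13)-en-12,8-olide, stereocentres as in the target | C=C1C(=O)O[C@@H]2[C@H](O[Si](C)(C)C(C)(C)C)[C@H](C)CCC[C@@]3(C)O[C@@H]3[C@H](OC(=O)/C(C)=C/C)[C@@H]12 | intermediate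
29 | CNP0165329.2: (4R,5R,6R,7S,8S,9R,10R)-4,5-epoxy-9-hydroxy-6-[(E)-2-methylbut-2-enoyloxy]germacr-11(13)-en-12,8-olide | C=C1C(=O)O[C@@H]2[C@H](O)[C@H](C)CCC[C@@]3(C)O[C@@H]3[C@H](OC(=O)/C(C)=C/C)[C@@H]12 | target

**Step count and risks**

Total step count: 19. Longest linear sequence: 19 steps (fully linear from 1).

Steps most likely to fail:

1. Step 16 (key step). The process at risk is facial control in the C7–C8 bond formation: the Felkin preference at C9 and the intrinsic bias of the C6 centre may be mismatched, giving the cis-fused or C7/C8-epimeric ring. Competing processes are oligomerisation and vinylogous β-elimination of the C6 silyloxy group from the allylchromium species.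
Fallback (sets out from 17, returns at 25): the conjugate hydroalumination of step 12 is run on 17 and the α-metallated enoate is alkylated, after transmetallation to copper, with iodomethylboronic acid pinacol ester to give the pinacol allylboronate F1, in which C6 is trans to the CH2B group. DDQ in buffered CH2Cl2 should then give the primary alcohol F2, and Dess–Martin oxidation the boronate aldehyde F3. F3 would be cyclised at high dilution by a thermal or Sc(OTf)3-catalysed type-I allylboration; this reagent is configurationally stable, cannot eliminate the silyloxy group, and reads its geometry out through a chair transition state as the 7,8-anti adduct. Acid-promoted lactonisation of the borate would then give 25.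

2. Step 12. The processes at risk are competing 1,2-reduction of the ester or reductive opening of the oxirane by the aluminium hydride, and incomplete capture of the vinylalane by formaldehyde.
Fallback (sets out from 17, returns at 19): Pd(0)-catalysed syn-hydrostannation (Bu3SnH, Pd(PPh3)4, THF, 0 °C) should place tin at the α-carbon and give the α-stannyl enoate F4. Iododestannylation with I2 in CH2Cl2 gives the α-iodo enoate F5 with retention, and Stille coupling of F5 with (tributylstannyl)methanol (Pd(PPh3)4, dioxane, 80 °C) should give 19 with the same alkene geometry.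

3. Step 10. The process at risk is poor facial selectivity in the acetylide addition to the epoxy aldehyde (Felkin versus anti-Felkin), which would give a C6 epimer mixture.
Fallback (sets out from 16 as the epimer mixture, returns at 16): Dess–Martin oxidation of the mixture should give the ynone F6. It would then be reduced under reagent control by a Midland reduction with the Alpine-borane enantiomer that delivers hydride to the required face (by the usual model, the reagent from (−)-α-pinene), returning the single (4R)-carbinol 16.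

**Further compounds**

F1 | step 16 | pinacol allylboronate: methyl (2Z)-2-[(pinacolboryl)methyl]-4-(TESO)-4-(epoxyalkyl)but-2-enoate, PMB ether, C6 trans to CH2B | COc1ccc(COC[C@H](O[Si](C)(C)C(C)(C)C)[C@H](C)CCC[C@@]2(C)O[C@@H]2[C@H](O[Si](CC)(CC)CC)/C=C(/CB3OC(C)(C)C(C)(C)O3)C(=O)OC)cc1
F2 | step 16 | primary alcohol of the allylboronate (PMB removed) | OC[C@H](O[Si](C)(C)C(C)(C)C)[C@H](C)CCC[C@@]1(C)O[C@@H]1[C@H](O[Si](CC)(CC)CC)/C=C(/CB2OC(C)(C)C(C)(C)O2)C(=O)OC
F3 | step 16 | boronate aldehyde (allylboration precursor) | O=C[C@H](O[Si](C)(C)C(C)(C)C)[C@H](C)CCC[C@@]1(C)O[C@@H]1[C@H](O[Si](CC)(CC)CC)/C=C(/CB2OC(C)(C)C(C)(C)O2)C(=O)OC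
F4 | step 12 | α-(tributylstannyl) enoate from syn-hydrostannation of 17 | COc1ccc(COC[C@H](O[Si](C)(C)C(C)(C)C)[C@H](C)CCC[C@@]2(C)O[C@@H]2[C@H](O[Si](CC)(CC)CC)/C=C(/[Sn](CCCC)(CCCC)CCCC)C(=O)OC)cc1
F5 | step 12 | α-iodo enoate | COc1ccc(COC[C@H](O[Si](C)(C)C(C)(C)C)[C@H](C)CCC[C@@]2(C)O[C@@H]2[C@H](O[Si](CC)(CC)CC)/C=C(/I)C(=O)OC)cc1
F6 | step 10 | epoxy ynone: methyl 4-oxo-4-(epoxyalkyl)but-2-ynoate | COc1ccc(COC[C@H](O[Si](C)(C)C(C)(C)C)[C@H](C)CCC[C@@]2(C)O[C@@H]2C(=O)C#CC(=O)OC)cc1
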